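Each 2-pyranone is bonded through C6 to a quaternary carbon of the cyclobutane. Its O1–C6–C5 segment is therefore the enol of a methyl ketone, and C2–C3(Me)–C4 is a methylmalonyl unit. Both heterocycles are cut at C4–C5 and O1–C2, which leads back to a cis-3,4-diacetyl-3,4-dimethylcyclobutane-1,2-dicarboxylate. In one operation the key step joins the bis(trimethylsilyl enol ether) of this diketone with two molecules of methylmalonyl dichloride. This makes four bonds and both pyranone rings without touching the four ring stereocentres. The precursor is a meso dibenzyl ester with two 1-(silyloxy)vinyl groups on one face and Me, CO2Bn, CO2Bn, Me on the other. It comes from ozonolysis of a tetramethylbicyclo[2.2.0]hexene.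

Key step: step 8

Assumption: the target SMILES is read as the meso (1R,2S,3R,4S) isomer, with both methyls and both carboxyls on one face of the cyclobutane and both pyranones on the other. The half-ester of step 4 is racemic. The cycloadduct of step 1 is drawn endo, an orientation that step 2 erases.

Step 1
Reactants: 1 but-2-yne (2 equiv); 2 maleic anhydride
Product: 5 endo-1,4,5,6-tetramethylbicyclo[2.2.0]hex-5-ene-2,3-dicarboxylic anhydride (meso; anhydride ring on the same side of the cyclobutane as the C5=C6 bridge), via tetramethylcyclobutadiene·AlCl3 complex 3 (not isolated), via free tetramethylcyclobutadiene 4 (not isolated)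
Conditions: AlCl3 (1 equiv), CH2Cl2, 0 °C; then 2, −40 °C; then DMSO, −40 °C → rt
Reagents that add atoms: none
Why: AlCl3 cyclodimerises but-2-yne to a σ-bound cyclobutadiene complex, the donor DMSO strips the AlCl3, and the liberated antiaromatic diene is caught at once by the electron-poor alkene in a suprafacial Diels–Alder-type trapping, so the two C–H centres stay cis as in 2, the bridgehead methyls are cis by ring constraint, and the endo rule puts the anhydride under the new double bond.

Step 2
Reactants: 5 endo-1,4,5,6-tetramethylbicyclo[2.2.0]hex-5-ene-2,3-dicarboxylic anhydride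
Product: 6 cis-3,4,5,6-tetramethylcyclohexa-3,5-diene-1,2-dicarboxylic anhydride (meso)
Conditions: xylenes, 140 °C, Ar
Reagents that add atoms: none
Why: Thermal valence isomerisation of a bicyclo[2.2.0]hex-2-ene, in which strain release breaks the doubly allylic central C1–C4 bond and gives the cyclohexa-1,3-diene while C2 and C3 are not involved, so the cis ring fusion is kept and the diene is formed with no dienophile present that could add to it a second time.

Step 3
Reactants: 6 cis-3,4,5,6-tetramethylcyclohexa-3,5-diene-1,2-dicarboxylic anhydride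
Product: 7 exo-1,4,5,6-tetramethylbicyclo[2.2.0]hex-5-ene-2,3-dicarboxylic anhydride (meso; anhydride ring cis to both bridgehead methyls and anti to the C5=C6 bridge)
Conditions: hν (300 nm lamps, quartz), degassed Et2O, 0 °C
Reagents that add atoms: none
Why: Photochemical disrotatory 4π electrocyclisation of a cyclohexa-1,3-diene, the reaction known for the parent cis-1,2-dihydrophthalic anhydride, in which the fused five-membered ring shuts off the competing conrotatory 6π opening, disrotation makes the two new quaternary centres cis, and folding of the emerging cyclobutene away from the anhydride ring (no stacking of the two rings inside the bicycle) should place the anhydride exo, whereas closure on the other face only gives back 5, which re-enters at step 2.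

Step 4
Reactants: 7 exo-1,4,5,6-tetramethylbicyclo[2.2.0]hex-5-ene-2,3-dicarboxylic anhydride
Product: 9 dibenzyl exo,exo-1,4,5,6-tetramethylbicyclo[2.2.0]hex-5-ene-2,3-dicarboxylate (meso), via racemic monobenzyl half-ester 8 (not isolated)
Conditions: BnOH, DMAP (cat.), DMF, rt; then Cs2CO3, BnBr, rt
Reagents that add atoms: benzyl alcohol OCc1ccccc1; benzyl bromide BrCc1ccccc1
Why: DMAP-catalysed alcoholysis of the cyclic anhydride and SN2 O-benzylation of the resulting caesium carboxylate are standard and leave the α-C–H bonds alone, so the exo,cis configuration is carried over, and benzyl is chosen because it leaves at the end by neutral hydrogenolysis instead of a hydrolysis that would endanger the pyranone lactones.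

Step 5
Reactants: 9 dibenzyl exo,exo-1,4,5,6-tetramethylbicyclo[2.2.0]hex-5-ene-2,3-dicarboxylate
Product: 10 dibenzyl (1R,2S,3R,4S)-3,4-diacetyl-3,4-dimethylcyclobutane-1,2-dicarboxylate (meso; both acetyls on one face; both methyls and both esters on the other)
Conditions: O3, CH2Cl2/MeOH, −78 °C; then Me2S, −78 °C → rt
Reagents that add atoms: ozone [O-][O+]=O
Why: Criegee ozonolysis with reductive work-up, in which the strained, electron-rich tetraalkyl C5=C6 bond reacts far faster with ozone than the benzyl rings, and since both alkene carbons already carry a methyl group the cleavage gives the two methyl ketones directly, cis to each other and trans to the esters because they were the two ends of the anti bridge.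

Step 6
Reactants: 10 dibenzyl (1R,2S,3R,4S)-3,4-diacetyl-3,4-dimethylcyclobutane-1,2-dicarboxylate
Product: 11 dibenzyl (1R,2S,3R,4S)-3,4-dimethyl-3,4-bis[1-(trimethylsilyloxy)ethenyl]cyclobutane-1,2-dicarboxylate (meso)
Conditions: TMSOTf (2.4 equiv), Et3N (4 equiv), CH2Cl2, 0 °C; cold aq NaHCO3/pentane work-up, used crude
Reagents that add atoms: trimethylsilyl trifluoromethanesulfonate C[Si](C)(C)OS(=O)(=O)C(F)(F)F
Why: Soft enolisation with a silyl triflate and a tertiary amine, in which each acetyl group hangs on a quaternary carbon and can enolise only toward its CH3, ketones are silylated much faster than esters so the ester α-centres are not disturbed, and aldol closure between the two arms would be a disfavoured 5-(enolendo)-exo-trig process.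

Step 7
Reactants: 12 methylmalonic acid
Product: 13 methylmalonyl dichloride
Conditions: SOCl2 (neat), 50 → 60 °C; vacuum distillation
Reagents that add atoms: thionyl chloride O=S(Cl)Cl
Why: Standard conversion of a malonic acid into its dichloride with thionyl chloride, kept at moderate temperature to limit ketene formation and decarboxylation, the product being distilled and used fresh.

Step 8
Reactants: 11 dibenzyl (1R,2S,3R,4S)-3,4-dimethyl-3,4-bis[1-(trimethylsilyloxy)ethenyl]cyclobutane-1,2-dicarboxylate; 13 methylmalonyl dichloride (3 equiv)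
Product: 15 dibenzyl (1R,2S,3R,4S)-3,4-bis(4-hydroxy-3-methyl-2-oxo-2H-pyran-6-yl)-3,4-dimethylcyclobutane-1,2-dicarboxylate (meso), via bis(β-diketone acid chloride) 14 (not isolated)
Conditions: 13 in Et2O, −78 °C; slow addition of 11; −78 °C → rt
Reagents that add atoms: none
Why: The terminal carbon of each silyl enol ether attacks one C(=O)Cl group of 13 (or the chlorocarbonyl ketene formed from it by loss of HCl), Me3SiCl departs and the C4–C5 bond of a β-diketone acid chloride is made. The enol oxygen of the former acetyl group then acylates on the remaining acid chloride, forming O1–C2, and tautomerisation gives the 4-hydroxy-2-pyranone. This is the known [3+3] annulation of silyl enol ethers with malonyl dichlorides, here run twice on one molecule. Both rings close in the 6-exo-trig mode, oxygen adding to an acyl carbon whose C=O lies outside the forming ring. No stereocentre is created, since C3 of each pyranone ends up sp2, and the four cyclobutane centres are safe because no base is present. The step needs C-acylation before O-acylation, one dichloride per arm and a single regiochemistry, which are secured by the carbon nucleophilicity of the silyl enol ether, by inverse addition into excess 13 so that six-membered lactonisation outruns bridging of the two arms, and by the quaternary ring carbons, which leave only the CH2 terminus open to attack.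

Step 9
Reactants: 15 dibenzyl (1R,2S,3R,4S)-3,4-bis(4-hydroxy-3-methyl-2-oxo-2H-pyran-6-yl)-3,4-dimethylcyclobutane-1,2-dicarboxylate
Product: 16 dibenzyl (1R,2S,3R,4S)-3,4-bis(4-methoxy-3-methyl-2-oxo-2H-pyran-6-yl)-3,4-dimethylcyclobutane-1,2-dicarboxylate (meso)
Conditions: Me2SO4 (2.5 equiv), K2CO3, acetone, rt → 40 °C
Reagents that add atoms: dimethyl sulfate COS(=O)(=O)OC
Why: Williamson-type O-alkylation of a vinylogous carboxylic acid, in which the pyranolate is methylated by the hard electrophile at the C4 oxygen as is usual for 4-hydroxy-2-pyranones, C3 is blocked by its methyl group, and the weak heterogeneous base does not epimerise the ester α-centres.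

Step 10
Reactants: 16 dibenzyl (1R,2S,3R,4S)-3,4-bis(4-methoxy-3-methyl-2-oxo-2H-pyran-6-yl)-3,4-dimethylcyclobutane-1,2-dicarboxylate
Product: 17 (1R,2S,3R,4S)-3,4-bis(4-methoxy-3-methyl-2-oxo-2H-pyran-6-yl)-3,4-dimethylcyclobutane-1,2-dicarboxylic acid (CNP0574758.1)
Conditions: H2 (1 atm), Pd/C, EtOAc, rt
Reagents that add atoms: none
Why: Catalytic hydrogenolysis of benzyl esters, which runs under neutral conditions much faster than any reduction of the fully conjugated 4-methoxy-2-pyranones, so the lactones, the enol methyl ethers and the cis configuration of the two carboxyl-bearing centres are untouched.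

Compound list
1 | but-2-yne | CC#CC | starting material
2 | maleic anhydride | O=C1OC(=O)C=C1 | starting material
3 | tetramethylcyclobutadiene·AlCl3 σ-complex (cyclobutenyl cation/trichloroaluminate zwitterion) | C[C+]1C(C)=C(C)C1(C)[Al-](Cl)(Cl)Cl | intermediate
4 | 1,2,3,4-tetramethylcyclobuta-1,3-diene | CC1=C(C)C(C)=C1C | intermediate
5 | endo-1,4,5,6-tetramethylbicyclo[2.2.0]hex-5-ene-2,3-dicarboxylic anhydride (meso) | CC1=C(C)[C@@]2(C)[C@H]3C(=O)OC(=O)[C@H]3[C@@]12C | intermediate
6 | cis-3,4,5,6-tetramethylcyclohexa-3,5-diene-1,2-dicarboxylic anhydride (meso) | CC1=C(C)C(C)=C(C)[C@@H]2C(=O)OC(=O)[C@H]12 | intermediate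
7 | exo-1,4,5,6-tetramethylbicyclo[2.2.0]hex-5-ene-2,3-dicarboxylic anhydride (meso) | CC1=C(C)[C@@]2(C)[C@@H]3C(=O)OC(=O)[C@@H]3[C@@]12C | intermediate
8 | exo,exo-3-(benzyloxycarbonyl)-1,4,5,6-tetramethylbicyclo[2.2.0]hex-5-ene-2-carboxylic acid (racemic, one enantiomer drawn) | CC1=C(C)[C@@]2(C)[C@H](C(=O)O)[C@H](C(=O)OCc3ccccc3)[C@@]12C | intermediate
9 | dibenzyl exo,exo-1,4,5,6-tetramethylbicyclo[2.2.0]hex-5-ene-2,3-dicarboxylate (meso) | CC1=C(C)[C@@]2(C)[C@H](C(=O)OCc3ccccc3)[C@H](C(=O)OCc3ccccc3)[C@@]12C | intermediate
10 | dibenzyl (1R,2S,3R,4S)-3,4-diacetyl-3,4-dimethylcyclobutane-1,2-dicarboxylate | CC(=O)[C@@]1(C)[C@H](C(=O)OCc2ccccc2)[C@H](C(=O)OCc2ccccc2)[C@@]1(C)C(C)=O | intermediate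
11 | dibenzyl (1R,2S,3R,4S)-3,4-dimethyl-3,4-bis[1-(trimethylsilyloxy)ethenyl]cyclobutane-1,2-dicarboxylate | C=C(O[Si](C)(C)C)[C@@]1(C)[C@H](C(=O)OCc2ccccc2)[C@H](C(=O)OCc2ccccc2)[C@@]1(C)C(=C)O[Si](C)(C)C | intermediate
12 | methylmalonic acid | CC(C(=O)O)C(=O)O | starting material
13 | methylmalonyl dichloride | CC(C(=O)Cl)C(=O)Cl | intermediate
14 | dibenzyl 3,4-bis(5-chloro-4-methyl-3,5-dioxopentanoyl)-3,4-dimethylcyclobutane-1,2-dicarboxylate (side-chain CHMe centres undefined) | CC(C(=O)Cl)C(=O)CC(=O)[C@@]1(C)[C@H](C(=O)OCc2ccccc2)[C@H](C(=O)OCc2ccccc2)[C@@]1(C)C(=O)CC(=O)C(C)C(=O)Cl | intermediate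
15 | dibenzyl (1R,2S,3R,4S)-3,4-bis(4-hydroxy-3-methyl-2-oxo-2H-pyran-6-yl)-3,4-dimethylcyclobutane-1,2-dicarboxylate | Cc1c(O)cc([C@@]2(C)[C@H](C(=O)OCc3ccccc3)[C@H](C(=O)OCc3ccccc3)[C@@]2(C)c2cc(O)c(C)c(=O)o2)oc1=O | intermediate
16 | dibenzyl (1R,2S,3R,4S)-3,4-bis(4-methoxy-3-methyl-2-oxo-2H-pyran-6-yl)-3,4-dimethylcyclobutane-1,2-dicarboxylate | COc1cc([C@@]2(C)[C@H](C(=O)OCc3ccccc3)[C@H](C(=O)OCc3ccccc3)[C@@]2(C)c2cc(OC)c(C)c(=O)o2)oc(=O)c1C | intermediate
17 | (1R,2S,3R,4S)-3,4-bis(4-methoxy-3-methyl-2-oxo-2H-pyran-6-yl)-3,4-dimethylcyclobutane-1,2-dicarboxylic acid | COc1cc([C@@]2(C)[C@H](C(=O)O)[C@H](C(=O)O)[C@@]2(C)c2cc(OC)c(C)c(=O)o2)oc(=O)c1C | target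

Total steps: 10. Longest linear sequence: 9 (steps 1–6 and 8–10; step 7 is a one-step branch).

Steps most likely to fail

Step 8. The HCl released by the first lactonisation may protodesilylate the second enol ether before it is acylated. One malonyl unit may also link two arms or two molecules, so the double annulation stops halfway or oligomerises. The fallback separates bond formation from ring closure. Setting out from 11, each enol ether is C-acylated with the mono-acid chloride methyl 3-chloro-2-methyl-3-oxopropanoate (CH2Cl2, −78 °C → rt, ZnCl2 if needed). This reagent has a single reactive acyl group and releases no HCl. It gives dibenzyl 3,4-bis(5-methoxy-4-methyl-3,5-dioxopentanoyl)-3,4-dimethylcyclobutane-1,2-dicarboxylate F1. A separate base-induced lactonisation with loss of methanol (DBU, toluene, 60 °C), the standard closure of 3,5-dioxo esters, comes back to the route at 15.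

Step 3. The sterically twisted, fully substituted diene may relax without closing, and facial selectivity may be poor. Wrong-face closure costs no material, since it regenerates 5. The fallback uses a flatter, less substituted diene and builds the acetyl groups afterwards.
- Setting out from 2, commercial 2,5-dimethylthiophene is oxidised (mCPBA, BF3·OEt2, CH2Cl2, −20 °C) in the presence of 2 to 2,5-dimethylthiophene 1-oxide F2.
- This is trapped in the flask as endo-1,4-dimethyl-7-thiabicyclo[2.2.1]hept-5-ene-2,3-dicarboxylic anhydride 7-oxide F3 (S=O oxygen over the anhydride-bearing bridge).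
- After removal of all dienophile, cheletropic loss of SO (toluene, 110 °C, Ar) gives cis-3,6-dimethylcyclohexa-3,5-diene-1,2-dicarboxylic anhydride F4, the closest relative of the parent dihydrophthalic anhydride.
- Irradiation closes it to exo-1,4-dimethylbicyclo[2.2.0]hex-5-ene-2,3-dicarboxylic anhydride F5.
- BnOH/DMAP, then Cs2CO3/BnBr, lead through the racemic monobenzyl half-ester F6 to dibenzyl exo,exo-1,4-dimethylbicyclo[2.2.0]hex-5-ene-2,3-dicarboxylate F7.
- Ozonolysis with Me2S work-up gives the non-enolisable dibenzyl 3,4-diformyl-3,4-dimethylcyclobutane-1,2-dicarboxylate F8.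
- MeTi(OiPr)3 (Et2O, −40 → 0 °C) adds to both formyl groups without touching the esters and gives dibenzyl 3,4-bis(1-hydroxyethyl)-3,4-dimethylcyclobutane-1,2-dicarboxylate F9 (carbinol configuration irrelevant).
- Dess–Martin oxidation comes back to the route at 10.

Step 1. Trapping may be inefficient because the liberated cyclobutadiene dimerises or the AlCl3-activated anhydride degrades before cycloaddition. The fallback generates the diene reductively, without AlCl3. Setting out from 1, chlorinative cyclodimerisation (Cl2, BF3, CH2Cl2, low temperature) gives 3,4-dichloro-1,2,3,4-tetramethylcyclobut-1-ene F10. Dechlorination with zinc dust (Et2O, rt) in the presence of 2 releases 4 slowly, so it meets excess dienophile, and comes back to the route at 5.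

Further compounds
F1 | step 8 | dibenzyl 3,4-bis(5-methoxy-4-methyl-3,5-dioxopentanoyl)-3,4-dimethylcyclobutane-1,2-dicarboxylate | COC(=O)C(C)C(=O)CC(=O)[C@@]1(C)[C@H](C(=O)OCc2ccccc2)[C@H](C(=O)OCc2ccccc2)[C@@]1(C)C(=O)CC(=O)C(C)C(=O)OC
F2 | step 3 | 2,5-dimethylthiophene 1-oxide | CC1=CC=C(C)S1=O
F3 | step 3 | endo-1,4-dimethyl-7-thiabicyclo[2.2.1]hept-5-ene-2,3-dicarboxylic anhydride 7-oxide | C[C@]12C=C[C@](C)([S@]1=O)[C@H]3C(=O)OC(=O)[C@@H]23
F4 | step 3 | cis-3,6-dimethylcyclohexa-3,5-diene-1,2-dicarboxylic anhydride | CC1=CC=C(C)[C@@H]2C(=O)OC(=O)[C@H]12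
F5 | step 3 | exo-1,4-dimethylbicyclo[2.2.0]hex-5-ene-2,3-dicarboxylic anhydride | C1=C[C@@]2(C)[C@@H]3C(=O)OC(=O)[C@@H]3[C@@]12C
F6 | step 3 | exo,exo-3-(benzyloxycarbonyl)-1,4-dimethylbicyclo[2.2.0]hex-5-ene-2-carboxylic acid (racemic) | C1=C[C@@]2(C)[C@H](C(=O)O)[C@H](C(=O)OCc3ccccc3)[C@@]12C
F7 | step 3 | dibenzyl exo,exo-1,4-dimethylbicyclo[2.2.0]hex-5-ene-2,3-dicarboxylate | C1=C[C@@]2(C)[C@H](C(=O)OCc3ccccc3)[C@H](C(=O)OCc3ccccc3)[C@@]12C
F8 | step 3 | dibenzyl (1R,2S,3R,4S)-3,4-diformyl-3,4-dimethylcyclobutane-1,2-dicarboxylate | O=C[C@@]1(C)[C@H](C(=O)OCc2ccccc2)[C@H](C(=O)OCc2ccccc2)[C@@]1(C)C=O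
F9 | step 3 | dibenzyl 3,4-bis(1-hydroxyethyl)-3,4-dimethylcyclobutane-1,2-dicarboxylate (carbinol centres undefined) | CC(O)[C@@]1(C)[C@H](C(=O)OCc2ccccc2)[C@H](C(=O)OCc2ccccc2)[C@@]1(C)C(C)O
F10 | step 1 | 3,4-dichloro-1,2,3,4-tetramethylcyclobut-1-ene (configuration at C3/C4 immaterial) | CC1=C(C)C(C)(Cl)C1(C)Cl
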